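**Assumptions:** Epichlorohydrin (racemic), pent-1-en-4-yne, ethyl 3-amino-3-thioxopropanoate (ethyl thiomalonamate) and but-3-yn-1-amine·HCl are taken as commercial. The target carbinol is (R) by CIP. The (S,S)-salen-Co catalyst is assumed to leave the (S)-epoxide, as it does for simple terminal epoxides; this should be confirmed by the ee of alcohol **14** (Mosher ester or chiral HPLC).

## Retrosynthesis
- The Z,Z-diene unit comes from a skipped enyne and a conjugated enyne by Zn(Cu/Ag) semi-reduction (Boland type). The conjugated enyne comes from Sonogashira coupling of a terminal homopropargylic alcohol with the 2-bromoalkene carbamate (methyl N-(3-bromobut-3-en-1-yl)carbamate).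
- The (R)-carbinol comes from an (S)-terminal epoxide (hydrolytic kinetic resolution, HKR) opened by acetylide at the CH2 terminus. The epoxide comes from the α,α-dimethyl aldehyde by Corey–Chaykovsky methylenation, and the aldehyde from the ester.
- The gem-dimethyl group comes from double methylation of a thiazol-2-ylacetate. The thiazole is formed by Hantzsch condensation of ethyl thiomalonamate with an α-chloroketone, which is made from epichlorohydrin, the lithium acetylide of pent-1-en-4-yne, and oxidation.
- Ring order: the thiazole is formed first (Step 3). The oxirane is a transient ring, formed and resolved in Steps 6–7 and opened in Step 8. No other rings are present.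

## Route

**Step 1**
Reactants: **1** epichlorohydrin (racemic); **2** pent-1-en-4-yne
Product: **3** 1-chloroocta-7-en-4-yn-2-ol
Conditions: **2**, n-BuLi, THF, –78 °C; then BF3·OEt2, then **1**, –78 °C
Reagents that add atoms: none
Why: The lithium acetylide opens the epoxide at its terminal CH2 under BF3 activation (Yamaguchi epoxide opening), giving the chlorohydrin. The new carbinol stereocentre is irrelevant because it is oxidised in Step 2.

**Step 2**
Reactants: **3**
Product: **4** 1-chloroocta-7-en-4-yn-2-one
Conditions: DMP, NaHCO3, CH2Cl2, 0 °C
Reagents that add atoms: none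
Why: Dess–Martin oxidation is neutral and buffered, which avoids base-promoted isomerisation of the β,γ-alkynyl ketone to an allenyl ketone or ynenone.

**Step 3**
Reactants: **4**; **5** ethyl 3-amino-3-thioxopropanoate
Product: **6** ethyl 2-[4-(hex-5-en-2-yn-1-yl)thiazol-2-yl]acetate
Conditions: EtOH, reflux
Reagents that add atoms: none
Why: Hantzsch thiazole synthesis. S-alkylation of the thioamide by the α-chloroketone is followed by cyclodehydration, forming the thiazole and placing the enyne chain at C4.

**Step 4**
Reactants: **6**; **7** iodomethane
Product: **8** ethyl 2-methyl-2-[4-(hex-5-en-2-yn-1-yl)thiazol-2-yl]propanoate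
Conditions: NaH (2.2 equiv), **7** (2.5 equiv), DMF/THF, 0 °C → rt
Reagents that add atoms: iodomethane, CI (adds two CH3)
Why: The ester-flanked thiazolylacetate CH2 is the most acidic site, so sequential enolate alkylation installs the quaternary gem-dimethyl carbon.

**Step 5**
Reactants: **8**
Product: **9** 2-methyl-2-[4-(hex-5-en-2-yn-1-yl)thiazol-2-yl]propanal
Conditions: DIBAL-H (1.2 equiv), toluene, –78 °C
Reagents that add atoms: none
Why: DIBAL partial reduction stops at the stable tetrahedral aluminate at –78 °C, and the α-quaternary aldehyde released on work-up cannot enolise. The internal alkyne and the terminal alkene are untouched.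

**Step 6**
Reactants: **9**; **10** trimethylsulfonium iodide
Product: **11** racemic 2-[2-(oxiran-2-yl)propan-2-yl]-4-(hex-5-en-2-yn-1-yl)thiazole
Conditions: **10**, n-BuLi (slightly less than 1 equiv relative to **10**), THF, –10 °C; add **9**, → rt
Reagents that add atoms: trimethylsulfonium iodide, C[S+](C)C.[I-] (adds one CH2, which becomes the epoxide CH2)
Why: Corey–Chaykovsky methylenation with dimethylsulfonium methylide. Using the sulfonium salt in slight excess over n-BuLi leaves no free BuLi to deprotonate the thiazole or the doubly activated CH2. The new stereocentre is formed racemic and is resolved in Step 7.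

**Step 7**
Reactants: **11**
Product: **12** (S)-epoxide, C=CCC#CCc1csc(C(C)(C)[C@H]2CO2)n1
Conditions: (S,S)-(salen)Co(III)OAc (3–5 mol%), H2O (0.55 equiv), THF, 0 °C → rt, 24 h
Reagents that add atoms: none (the water ends up in the separable diol by-product)
Why: Jacobsen hydrolytic kinetic resolution. The catalyst hydrolyses the (R)-epoxide faster and leaves the (S)-epoxide, which sets the carbinol stereocentre (≤50% yield).

**Step 8**
Reactants: **12**; **13** lithium acetylide–ethylenediamine complex
Product: **14** (R)-homopropargylic alcohol, C=CCC#CCc1csc(C(C)(C)[C@H](O)CC#C)n1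
Conditions: **13**, DMSO/THF, rt → 40 °C
Reagents that add atoms: lithium acetylide, [Li]C#C (adds the C2 alkyne unit)
Why: SN2 opening at the unhindered epoxide CH2 leaves the stereocentre untouched. The (S)-epoxide becomes the (R)-alcohol only because the CIP priorities change (the ring CH2 outranks the quaternary carbon in the epoxide, but the quaternary carbon outranks the CH2 in the alcohol).

**Step 9**
Reactants: **15** but-3-yn-1-amine hydrochloride; **16** methyl chloroformate
Product: **17** methyl N-(but-3-yn-1-yl)carbamate
Conditions: **16**, Et3N (2.2 equiv), CH2Cl2, 0 °C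
Reagents that add atoms: methyl chloroformate, COC(=O)Cl (adds CO2CH3)
Why: N-acylation of the free amine (liberated in situ by Et3N) gives the methyl carbamate.

**Step 10**
Reactants: **17**; **18** acetyl bromide
Product: **19** methyl N-(3-bromobut-3-en-1-yl)carbamate
Conditions: **18**, wet SiO2 (or Al2O3), CH2Cl2, rt
Reagents that add atoms: acetyl bromide, CC(=O)Br (generates HBr on the wet support; H and Br add across the alkyne and remain in the product)
Why: Surface-mediated Markovnikov hydrobromination of the terminal alkyne gives the 2-bromo-1-alkene.

**Step 11**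
Reactants: **14**; **19**
Product: **20** enyne, C=CCC#CCc1csc(C(C)(C)[C@H](O)CC#CC(=C)CCNC(=O)OC)n1
Conditions: Pd(PPh3)4 (5 mol%), CuI (10 mol%), i-Pr2NH, THF, rt → 45 °C
Reagents that add atoms: none
Why: Sonogashira coupling joins the terminal alkyne to the vinyl bromide and forms the 2-substituted conjugated enyne. The free OH, thiazole, internal alkyne and carbamate are tolerated, and the carbinol stereocentre is not involved.

**Step 12**
Reactants: **20**
Product: **21** micothiazole A (target)
Conditions: Zn(Cu/Ag), MeOH/H2O 1:1, 40 °C
Reagents that add atoms: none (only H)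
Why: Boland-type syn semi-reduction converts both internal alkynes (one conjugated, one skipped) to Z-alkenes. The terminal vinyl, the 1,1-disubstituted alkene, the thiazole, the carbamate and the carbinol are untouched.

## Compound list
1 | epichlorohydrin | ClCC1CO1 | starting material
2 | pent-1-en-4-yne | C=CCC#C | starting material
3 | 1-chloroocta-7-en-4-yn-2-ol | ClCC(O)CC#CCC=C | intermediate
4 | 1-chloroocta-7-en-4-yn-2-one | ClCC(=O)CC#CCC=C | intermediate
5 | ethyl 3-amino-3-thioxopropanoate | CCOC(=O)CC(N)=S | starting material
6 | ethyl 2-[4-(hex-5-en-2-yn-1-yl)thiazol-2-yl]acetate | CCOC(=O)Cc1nc(CC#CCC=C)cs1 | intermediate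
7 | iodomethane | CI | reagent (starting material)
8 | ethyl 2-methyl-2-[4-(hex-5-en-2-yn-1-yl)thiazol-2-yl]propanoate | CCOC(=O)C(C)(C)c1nc(CC#CCC=C)cs1 | intermediate
9 | 2-methyl-2-[4-(hex-5-en-2-yn-1-yl)thiazol-2-yl]propanal | O=CC(C)(C)c1nc(CC#CCC=C)cs1 | intermediate
10 | trimethylsulfonium iodide | C[S+](C)C.[I-] | reagent (starting material)
11 | racemic epoxide | C=CCC#CCc1csc(C(C)(C)C2CO2)n1 | intermediate
12 | (S)-epoxide | C=CCC#CCc1csc(C(C)(C)[C@H]2CO2)n1 | intermediate
13 | lithium acetylide (EDA complex) | [Li]C#C | reagent (starting material)
14 | (R)-homopropargylic alcohol | C=CCC#CCc1csc(C(C)(C)[C@H](O)CC#C)n1 | intermediate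
15 | but-3-yn-1-amine hydrochloride | C#CCCN.Cl | starting material
16 | methyl chloroformate | COC(=O)Cl | reagent (starting material)
17 | methyl N-(but-3-yn-1-yl)carbamate | C#CCCNC(=O)OC | intermediate
18 | acetyl bromide | CC(=O)Br | reagent (starting material)
19 | methyl N-(3-bromobut-3-en-1-yl)carbamate | C=C(Br)CCNC(=O)OC | intermediate
20 | conjugated/skipped bis-enyne | C=CCC#CCc1csc(C(C)(C)[C@H](O)CC#CC(=C)CCNC(=O)OC)n1 | intermediate
21 | micothiazole A, methyl N-[(4Z,7R)-8-{4-[(2Z)-hexa-2,5-dien-1-yl]-1,3-thiazol-2-yl}-7-hydroxy-8-methyl-3-methylidenenon-4-en-1-yl]carbamate | C=CC/C=C\Cc1csc(C(C)(C)[C@H](O)C/C=C\C(=C)CCNC(=O)OC)n1 | target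

## Totals
- **Total step count:** 12.
- **Longest linear sequence:** 10 steps (Steps 1 → 2 → 3 → 4 → 5 → 6 → 7 → 8 → 11 → 12). The carbamate bromide branch (Steps 9–10) runs in parallel and joins at Step 11.

## Three steps most likely to fail
1. **Step 7 (HKR):** The Lewis-basic thiazole may poison the Co catalyst, and the yield is capped at 50%. Fallback: bypass the epoxide by asymmetric propargylation of aldehyde **9** with a chiral allenylborane (Ipc2B-allenyl or a tartrate allenylboronate bearing a TMS group, enantiomer chosen to give the (R)-carbinol). Then remove the TMS group with K2CO3/MeOH to give **14** directly, which shortens the route by two steps (the Step 6–8 sequence is replaced by one propargylation and one desilylation).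
2. **Steps 2–3 (β,γ-alkynyl chloroketone, then Hantzsch):** The ketone can isomerise to an allenyl ketone or ynenone, and the chloroketone is a sluggish Hantzsch partner. Fallback: run the Hantzsch with 1,3-dichloroacetone and ethyl thiomalonamate, do the gem-dimethylation at 0 °C, and then attach the enyne chain to the 4-(chloromethyl)thiazole by Cu-catalysed sp3–sp coupling with pent-1-en-4-yne.
3. **Step 12 (double semi-reduction):** Over-reduction or incomplete Z-selectivity is possible, and the thiazole can hamper the metal surface. Fallback: replace the heterogeneous reduction with stepwise cis-hydroboration of each alkyne (Cy2BH, 1 equiv, 0 °C, alkyne-selective) followed by AcOH protonolysis.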